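# Proposed synthesis of CNP0263820.1 by a three-component conjunctive coupling and a Ni/Cr ring closure

## The problem

CNP0263820.1 is a monocyclic humulane-type acid. Its eleven-membered carbocycle is numbered here C1 to C11: C1 carries an exocyclic methylene (C15), C4=C5 is a trisubstituted olefin whose C5 bears the carboxyl carbon C14, C7 carries an angeloyloxy group, C9 is a gem-dimethyl quaternary carbon and C11 carries a free allylic hydroxyl.

- There is no ring fusion to lean on. An eleven-carbon chain must be assembled with the C4=C5 geometry fixed (C3 cis to C6, the ring-cis arrangement, E by the sequence rule), and a medium ring must then be closed against transannular strain and oligomerisation.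
- The two stereocentres, C7 (S) and C11 (S), lie 1,5 to each other across the quaternary C9. Neither can be expected to relay its configuration to the other, so each needs its own external control element.
- Several groups are fragile. The angelate isomerises to the tiglate under nucleophilic catalysis, base or prolonged heat. The C7 oxygen is gamma to the C14 carbonyl, so a free C7 carbinol next to a C14 ester can close to an alpha-alkylidene butyrolactone. The allylic carbinol beside a 1,1-disubstituted olefin does not tolerate strong acid. The acid must therefore be released last, under neutral conditions.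
- The feature that opens the key step is the environment of C7. It is a carbinol carbon flanked by C8 (a methylene on the quaternary C9) and by C6 (a methylene on the sp2 carbon C5). This is the R–CH(B)–CH2–C(sp2) pattern formed when a vinylboron ate complex undergoes a metal-induced 1,2-shift in the presence of an alkenyl electrophile. C7–C8, C5–C6 and the C7 configuration can therefore be made in one operation, with C9 carried in ready-made.
- A second feature is that C1(=C15H2)–C11(OH) is what a 2-haloalkene gives on addition to an aldehyde. This marks C1–C11 as the ring-closing bond.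

## Retrosynthesis

**Target 22 from ester 21.** The last cut is the O–alkyl bond of a 2-(trimethylsilyl)ethyl ester at C14. Unlike a tert-butyl or methyl ester, this ester is cleaved by fluoride alone, so neither acid (C11 carbinol, C1 methylene) nor hydroxide (angelate) meets the finished ring. The forward step only has to fragment the silylethyl group.

**Macrocycle 21 from iodo aldehyde 20.** The C1–C11 bond is cut. A cut at C2–C3 offers no functional handle, and a cut at C4=C5 would set the geometry of a trisubstituted olefin in the ring-forming event. The C1–C11 cut removes the ring and the C11 stereocentre together and maps the methylene/carbinol pair onto a 2-iodoalkene and an aldehyde. Compound 20 is acyclic with a single stereocentre. The forward reaction is a Ni/Cr-mediated closure at high dilution, helped by the gem-dimethyl group and the cis olefin. A chiral ligand on chromium must choose the aldehyde face, because C7 is too remote to do so.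

**Iodo aldehyde 20 from angelate 17, through alcohol 19 and iodide 18.** No skeletal bond is cut. The C11 aldehyde comes from a silyl ether and the C1 iodide from a triethylsilyl group. C1 is carried as a 1-silylalkene for three reasons:
- a second C(sp2)–halogen bond would compete for palladium in the key step;
- an alkyne would invite carbopalladation and would later need a Markovnikov hydrohalogenation next to a silyl ether;
- the vinylsilane is inert until N-iodosuccinimide replaces silicon by iodine at the same carbon.

The three silicon groups are then removed in a fixed order: C–Si by iodonium, O–Si by acidic methanol, and the ester by fluoride.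

**Angelate 17 from boronate 15, through carbinol 16.** The C7–O acyl bond and, before it, the C7–B bond are addressed. Acylating directly after oxidation means two free carbinols never have to be told apart after ring closure, and it removes the hydroxyl that could lactonise onto C14. Compound 15 contains every carbon of the chain.

**Boronate 15 from alkyllithium 13, vinylboronate 12 and bromo enoate 11, through ate complex 14.** C7–C8 and C5–C6 are cut together. The neighbouring cuts are weaker:
- C6–C7 by allylation of a C7 aldehyde would need a 2-carboxyallyl metal already bearing C4, and allylic transposition would place the new bond on the wrong carbon;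
- C7–C8 by epoxide opening would need a neopentyl-type nucleophile in an SN2 reaction;
- either would set C7 in a separate step.

The double cut gives three achiral pieces of eight, two and seven skeletal carbons. The forward reaction must be enantioselective at C7 and must retain the geometry of 11.

**Bromo enoate 11 from aldehyde 7 and ylide 9, through bromo ylide 10.** C4=C5 is cut by a Wittig reaction of a bromo-substituted stabilised ylide, which places the ester trans to the chain and so gives the (Z)-bromide. Aldehyde 7 comes from pent-4-yn-1-ol 5 by Markovnikov hydrosilylation to 6 and oxidation. Ylide 9 comes from the Bestmann ylide 8 and 2-(trimethylsilyl)ethanol.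

**Alkyllithium 13 from iodide 4.** Iodide 4 is reached from lactone 1 by reduction to diol 2, silylation of the unhindered hydroxyl to 3 and iodination of the neopentyl hydroxyl. The quaternary carbon is bought, not built.

## Roads not taken

**Alternative 1:** The ring is cut retrosynthetically by contracting it. The eleven-membered ketone A2 would arise from the cis-divinylcycloheptanol A1 by anionic oxy-Cope rearrangement of its potassium alkoxide, which forms C2–C3, breaks C5–C11 and delivers the C4=C5 olefin and a regiodefined C11 enolate.
- Merits: the expansion is unimolecular, needs no high dilution, and does not pay the entropic price of an end-to-end closure. On the certainty of ring formation this road is better than the chosen one.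
- Weak points: A1 needs a quaternary C5 (vinyl and protected hydroxymethyl) next to a tertiary carbinol C11 with the vinyl groups cis, on a cycloheptane that already carries the C7 stereocentre and the gem-dimethyl group. The olefin geometry depends on a chair or boat transition state in a flexible ring. After A2, C14 must still be raised by two oxidation levels, C1 methylenated and the C11 ketone reduced under substrate control only.
- Comparison: the chosen plan sets against the safer ring formation a convergent assembly with C14 at the acid level from the start, and ligand control at C11.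

**Alternative 2:** The C9–C10 bond is cut. Lewis-acid ionisation of the allylic phosphate in the farnesyl-like chain A3 would give an allyl cation that is captured by C9 of the silyloxy allylsilane terminus, closing the ring to the C7 ketone A4 after hydrolysis of the enol silane.
- Merits: this is the shortest way to the eleven-membered ring, and it creates the quaternary carbon and the ring in one biomimetic step from a cheap linear precursor. In step count to the carbocycle it beats the chosen plan.
- Weak points: A4 has the wrong functionality at both stereocentres. The C7 ketone is flanked by two methylenes, so enantioselective reduction has little to grip. The C11=C1 olefin with a C15 methyl must be transposed to the C11 carbinol and C1 methylene by an ene-type oxidation whose regiochemistry and facial selectivity have no controlling element. The cation can also be attacked at its tertiary terminus or eliminate, and the enoate must survive the Lewis acid.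
- Comparison: the chosen plan is longer, but its oxygen functions arrive at the right oxidation level and each stereocentre has a reagent-based control element.

**Alternative 3:** The C4=C5 olefin is cut. The twelve-membered sulfone A5, bridging C4 and C5, would be halogenated at C5 and deprotonated at C4, and the episulfone would lose SO2 to give the ring-cis enoate A6.
- Merits: ring closure is moved to a twelve-membered thioether formation, an easier event than carbon–carbon closure of an eleven-membered ring. Both carbinol stereocentres are set in acyclic precursors before any ring exists. On those two counts this road is as good as or better than the chosen one.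
- Weak points: the geometry of a trisubstituted, ester-bearing olefin is decided in the episulfone-forming step and is not secured by any element of A5. Halogenating base must be applied with the allylic silyl ether and the ester present. Two separate asymmetric operations are needed for C7 and C11. The endgame after A6 requires selective removal of one silyl ether, angeloylation, and acidic cleavage of a tert-butyl ester beside an allylic carbinol.
- Comparison: the chosen plan sets against this a single convergent step that fixes C7 and the olefin geometry from a geometrically pure bromide, a fluoride-only final deprotection, and an oxidation–reduction fallback at C11.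

Key step: step 8

Remark on the chemistry: the sense of induction of the chiral ligands in steps 8 and 14 cannot be assigned from first principles for these substrates. It is assumed that one enantiomer of each delivers the (7S) boronate and the (11S) carbinol and that it is identified in the first trial. The (Z) descriptor of 11 and the (E) descriptor of 15 to 22 denote the same geometry (C3 cis to C6); only the priorities at C5 change.

## Route

Step 1
Reactants: 1 3,3-dimethyloxolan-2-one (alpha,alpha-dimethyl-gamma-butyrolactone)
Product: 2 2,2-dimethylbutane-1,4-diol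
Conditions: LiAlH4, THF, 0 °C → rt
Reagents that add atoms: none
Why: Hydride reduction of a lactone to the diol; the quaternary carbon (future C9) is untouched.

Step 2
Reactants: 2 2,2-dimethylbutane-1,4-diol
Product: 3 4-[(tert-butyldimethylsilyl)oxy]-2,2-dimethylbutan-1-ol
Conditions: TBSCl (1.0 equiv), imidazole, CH2Cl2, −20 → 0 °C
Reagents that add atoms: tert-butyldimethylsilyl chloride, CC(C)(C)[Si](C)(C)Cl
Why: Selective monosilylation; the hydroxyl on the future C11 is unhindered, whereas the neopentyl hydroxyl on the future C8 is shielded by the adjacent quaternary carbon.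

Step 3
Reactants: 3 4-[(tert-butyldimethylsilyl)oxy]-2,2-dimethylbutan-1-ol
Product: 4 tert-butyl(4-iodo-3,3-dimethylbutoxy)dimethylsilane
Conditions: I2, PPh3, imidazole, toluene, 80 °C
Reagents that add atoms: iodine, II
Why: Appel-type iodination; the alkoxyphosphonium leaving group and the small iodide allow SN2 displacement at the neopentyl carbon on heating, without rearrangement, and imidazole keeps the silyl ether from acid.

Step 4
Reactants: 5 pent-4-yn-1-ol
Product: 6 4-(triethylsilyl)pent-4-en-1-ol
Conditions: Et3SiH, [Cp*Ru(MeCN)3]PF6 (1 mol%), CH2Cl2, 0 °C → rt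
Reagents that add atoms: triethylsilane, CC[SiH](CC)CC
Why: Ruthenium-catalysed Markovnikov hydrosilylation of a terminal alkyne places silicon on the internal carbon (future C1) and tolerates the free hydroxyl.

Step 5
Reactants: 6 4-(triethylsilyl)pent-4-en-1-ol
Product: 7 4-(triethylsilyl)pent-4-enal
Conditions: Dess–Martin periodinane, CH2Cl2, 0 °C → rt
Reagents that add atoms: none
Why: Dess–Martin oxidation of a primary alcohol to the aldehyde (future C4) under conditions that leave the vinylsilane alone.

Step 6
Reactants: 8 (triphenylphosphoranylidene)ketene (Bestmann ylide)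
Product: 9 2-(trimethylsilyl)ethyl (triphenylphosphoranylidene)acetate
Conditions: Me3SiCH2CH2OH, toluene, 80 °C
Reagents that add atoms: 2-(trimethylsilyl)ethanol, C[Si](C)(C)CCO
Why: Addition of an alcohol across the cumulated ylide gives the stabilised ester ylide directly; its two carbons become C5 and C14.

Step 7
Reactants: 7 4-(triethylsilyl)pent-4-enal; 9 2-(trimethylsilyl)ethyl (triphenylphosphoranylidene)acetate
Product: 11 2-(trimethylsilyl)ethyl (2Z)-2-bromo-6-(triethylsilyl)hepta-2,6-dienoate, via bromo ylide 10 (not isolated)
Conditions: 9, NBS, CH2Cl2, −20 °C; then 7, K2CO3, −20 °C → rt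
Reagents that add atoms: N-bromosuccinimide, O=C1CCC(=O)N1Br
Why: Bromination of the stabilised ylide and deprotonation give the bromo ylide, whose Wittig reaction places the ester trans to the chain as stabilised ylides do, so bromine ends cis to C3. NBS is consumed before the vinylsilane is introduced.

Step 8
Reactants: 4 tert-butyl(4-iodo-3,3-dimethylbutoxy)dimethylsilane; 12 2-ethenyl-4,4,5,5-tetramethyl-1,3,2-dioxaborolane (vinylboronic acid pinacol ester); 11 2-(trimethylsilyl)ethyl (2Z)-2-bromo-6-(triethylsilyl)hepta-2,6-dienoate
Product: 15 2-(trimethylsilyl)ethyl (2E)-2-[(2S)-6-[(tert-butyldimethylsilyl)oxy]-4,4-dimethyl-2-(4,4,5,5-tetramethyl-1,3,2-dioxaborolan-2-yl)hexyl]-6-(triethylsilyl)hepta-2,6-dienoate, via alkyllithium 13 (not isolated), via lithium vinylboron ate complex 14 (not isolated)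
Conditions: 4, t-BuLi (2.0 equiv), Et2O/pentane, −78 °C; 12, −78 °C → rt; solvent exchange to THF; 11, Pd(OAc)2 (3 mol%), (Sp,Sp)- or (Rp,Rp)-MandyPhos [1,1'-bis(diphenylphosphino)-2,2'-bis(alpha-dimethylaminobenzyl)ferrocene] (3.6 mol%), NaOTf, THF, 60 °C
Reagents that add atoms: none
Why: Lithium–iodine exchange converts 4 into 13, which adds to boron of 12 to give the four-coordinate vinylboronate 14. Zerovalent palladium, formed from Pd(OAc)2 and the bisphosphine, inserts into the C5–Br bond of 11 with retention; once NaOTf has removed bromide and iodide from the coordination sphere, the cationic alkenylpalladium binds the vinyl group of 14 and induces anti 1,2-migration of C8 from boron to C7 as C6 bonds to palladium, and reductive elimination forms C5–C6. The closest known reaction type is the palladium-catalysed enantioselective conjunctive cross-coupling of organolithium-derived vinylboron ate complexes with aryl and alkenyl triflates or halides; the alpha-bromo enoate and the beta-quaternary primary migrating group (sterically akin to (trimethylsilyl)methyl) are new members of classes already used. No ring is closed. The C7 stereocentre is set by the chiral bisphosphine on palladium, which differentiates the faces of the bound vinyl group; the enantiomer giving (7S) is used. The step needs the metallate shift to outrun direct transmetalation and insertion of the pendant alkene: the wide-bite-angle ligand and the cationic palladium favour the shift, and the triethylsilyl group on C1 makes the 1,1-disubstituted alkene a poor insertion partner. It also needs one site of oxidative addition, secured because C5–Br is the only carbon–halogen bond present, and retention of olefin geometry, which oxidative addition and reductive elimination both provide, so C3 stays cis to C6.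

Step 9
Reactants: 15 2-(trimethylsilyl)ethyl (2E)-2-[(2S)-6-[(tert-butyldimethylsilyl)oxy]-4,4-dimethyl-2-(4,4,5,5-tetramethyl-1,3,2-dioxaborolan-2-yl)hexyl]-6-(triethylsilyl)hepta-2,6-dienoate
Product: 16 2-(trimethylsilyl)ethyl (2E)-2-[(2S)-6-[(tert-butyldimethylsilyl)oxy]-2-hydroxy-4,4-dimethylhexyl]-6-(triethylsilyl)hepta-2,6-dienoate
Conditions: 30% H2O2, pH 7 phosphate buffer, THF, 0 °C → rt
Reagents that add atoms: hydrogen peroxide, OO
Why: Boronate oxidation proceeds by 1,2-migration of C7 from boron to oxygen with retention, so the (7S) carbinol results. The neutral buffer avoids alkoxide formation, and with it lactonisation onto C14 and conjugate attack on the enoate.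

Step 10
Reactants: 16 2-(trimethylsilyl)ethyl (2E)-2-[(2S)-6-[(tert-butyldimethylsilyl)oxy]-2-hydroxy-4,4-dimethylhexyl]-6-(triethylsilyl)hepta-2,6-dienoate
Product: 17 2-(trimethylsilyl)ethyl (2E)-2-[(2S)-6-[(tert-butyldimethylsilyl)oxy]-4,4-dimethyl-2-{[(2Z)-2-methylbut-2-enoyl]oxy}hexyl]-6-(triethylsilyl)hepta-2,6-dienoate
Conditions: angelic acid, 2,4,6-trichlorobenzoyl chloride, Et3N, toluene, rt; then 16, 80 °C
Reagents that add atoms: angelic acid [(2Z)-2-methylbut-2-enoic acid], C/C=C(/C)C(=O)O
Why: Yamaguchi-type mixed-anhydride esterification run without a nucleophilic catalyst, the condition that avoids reversible conjugate addition and hence Z to E isomerisation of the angeloyl unit. The C7–O bond is not touched, so configuration is retained, and acylation ends the lactonisation risk.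

Step 11
Reactants: 17 2-(trimethylsilyl)ethyl (2E)-2-[(2S)-6-[(tert-butyldimethylsilyl)oxy]-4,4-dimethyl-2-{[(2Z)-2-methylbut-2-enoyl]oxy}hexyl]-6-(triethylsilyl)hepta-2,6-dienoate
Product: 18 2-(trimethylsilyl)ethyl (2E)-2-[(2S)-6-[(tert-butyldimethylsilyl)oxy]-4,4-dimethyl-2-{[(2Z)-2-methylbut-2-enoyl]oxy}hexyl]-6-iodohepta-2,6-dienoate
Conditions: NIS, 2,6-lutidine, (CF3)2CHOH, 0 °C
Reagents that add atoms: N-iodosuccinimide, O=C1CCC(=O)N1I
Why: Ipso-iododesilylation of a vinylsilane: the iodonium ion formed on the electron-rich C1=C15 bond collapses with loss of silicon, leaving iodine on C1. The enoate and angelate olefins are electron-poor and inert.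

Step 12
Reactants: 18 2-(trimethylsilyl)ethyl (2E)-2-[(2S)-6-[(tert-butyldimethylsilyl)oxy]-4,4-dimethyl-2-{[(2Z)-2-methylbut-2-enoyl]oxy}hexyl]-6-iodohepta-2,6-dienoate
Product: 19 2-(trimethylsilyl)ethyl (2E)-2-[(2S)-6-hydroxy-4,4-dimethyl-2-{[(2Z)-2-methylbut-2-enoyl]oxy}hexyl]-6-iodohepta-2,6-dienoate
Conditions: CSA (cat.), MeOH/CH2Cl2, 0 °C
Reagents that add atoms: none
Why: Acid-catalysed methanolysis of a primary tert-butyldimethylsilyl ether; the silylethyl ester, the angelate and the iodoalkene are stable to dilute sulfonic acid in methanol.

Step 13
Reactants: 19 2-(trimethylsilyl)ethyl (2E)-2-[(2S)-6-hydroxy-4,4-dimethyl-2-{[(2Z)-2-methylbut-2-enoyl]oxy}hexyl]-6-iodohepta-2,6-dienoate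
Product: 20 2-(trimethylsilyl)ethyl (2E)-2-[(2S)-4,4-dimethyl-2-{[(2Z)-2-methylbut-2-enoyl]oxy}-6-oxohexyl]-6-iodohepta-2,6-dienoate
Conditions: Dess–Martin periodinane, CH2Cl2, 0 °C → rt
Reagents that add atoms: none
Why: Dess–Martin oxidation to the C11 aldehyde; the quaternary C9 in the beta position rules out elimination or epimerisation.

Step 14
Reactants: 20 2-(trimethylsilyl)ethyl (2E)-2-[(2S)-4,4-dimethyl-2-{[(2Z)-2-methylbut-2-enoyl]oxy}-6-oxohexyl]-6-iodohepta-2,6-dienoate
Product: 21 2-(trimethylsilyl)ethyl (1E,6S,10S)-6-hydroxy-8,8-dimethyl-5-methylidene-10-{[(2Z)-2-methylbut-2-enoyl]oxy}cycloundec-1-ene-1-carboxylate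
Conditions: CrCl2 (excess), (S)- or (R)-N-[2-(4-isopropyl-4,5-dihydrooxazol-2-yl)-6-methoxyphenyl]methanesulfonamide, Et3N, NiCl2 (cat.), THF, rt, slow addition of 20 (high dilution)
Reagents that add atoms: none
Why: Nozaki–Hiyama–Kishi reaction: zerovalent nickel inserts into the C1–I bond, transmetalation gives the alkenyl–trivalent chromium species, and this adds to the C11 aldehyde, tolerating both esters. The sulfonamide ligand on chromium selects the aldehyde face, and the ligand enantiomer giving (11S) is used. The gem-dimethyl group, the cis C4=C5 olefin and high dilution favour closure over oligomerisation.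

Step 15
Reactants: 21 2-(trimethylsilyl)ethyl (1E,6S,10S)-6-hydroxy-8,8-dimethyl-5-methylidene-10-{[(2Z)-2-methylbut-2-enoyl]oxy}cycloundec-1-ene-1-carboxylate
Product: 22 (1E,6S,10S)-6-hydroxy-8,8-dimethyl-5-methylidene-10-{[(2Z)-2-methylbut-2-enoyl]oxy}cycloundec-1-ene-1-carboxylic acid (CNP0263820.1)
Conditions: TASF, DMF, 0 °C → rt; cold dilute HCl work-up
Reagents that add atoms: none
Why: Fluoride attack on silicon of the 2-(trimethylsilyl)ethyl ester triggers beta-fragmentation to ethylene and the carboxylate. No hydroxide or strong acid is present, so the angelate geometry, the allylic carbinol and both stereocentres are preserved.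

## Compound list

1 | 3,3-dimethyloxolan-2-one (alpha,alpha-dimethyl-gamma-butyrolactone) | CC1(C)CCOC1=O | starting material
2 | 2,2-dimethylbutane-1,4-diol | OCC(C)(C)CCO | intermediate
3 | 4-[(tert-butyldimethylsilyl)oxy]-2,2-dimethylbutan-1-ol | OCC(C)(C)CCO[Si](C)(C)C(C)(C)C | intermediate
4 | tert-butyl(4-iodo-3,3-dimethylbutoxy)dimethylsilane | ICC(C)(C)CCO[Si](C)(C)C(C)(C)C | intermediate
5 | pent-4-yn-1-ol | C#CCCCO | starting material
6 | 4-(triethylsilyl)pent-4-en-1-ol | C=C(CCCO)[Si](CC)(CC)CC | intermediate
7 | 4-(triethylsilyl)pent-4-enal | C=C(CCC=O)[Si](CC)(CC)CC | intermediate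
8 | (triphenylphosphoranylidene)ketene (Bestmann ylide) | O=C=C=P(c1ccccc1)(c1ccccc1)c1ccccc1 | starting material
9 | 2-(trimethylsilyl)ethyl (triphenylphosphoranylidene)acetate | C[Si](C)(C)CCOC(=O)C=P(c1ccccc1)(c1ccccc1)c1ccccc1 | intermediate
10 | 2-(trimethylsilyl)ethyl bromo(triphenylphosphoranylidene)acetate (not isolated) | C[Si](C)(C)CCOC(=O)C(Br)=P(c1ccccc1)(c1ccccc1)c1ccccc1 | intermediate
11 | 2-(trimethylsilyl)ethyl (2Z)-2-bromo-6-(triethylsilyl)hepta-2,6-dienoate | C=C(CC/C=C(\Br)C(=O)OCC[Si](C)(C)C)[Si](CC)(CC)CC | intermediate
12 | 2-ethenyl-4,4,5,5-tetramethyl-1,3,2-dioxaborolane (vinylboronic acid pinacol ester) | C=CB1OC(C)(C)C(C)(C)O1 | starting material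
13 | {4-[(tert-butyldimethylsilyl)oxy]-2,2-dimethylbutyl}lithium (not isolated) | [Li]CC(C)(C)CCO[Si](C)(C)C(C)(C)C | intermediate
14 | lithium {4-[(tert-butyldimethylsilyl)oxy]-2,2-dimethylbutyl}(ethenyl)(pinacolato)borate (not isolated) | [Li+].C=C[B-]1(CC(C)(C)CCO[Si](C)(C)C(C)(C)C)OC(C)(C)C(C)(C)O1 | intermediate
15 | 2-(trimethylsilyl)ethyl (2E)-2-[(2S)-6-[(tert-butyldimethylsilyl)oxy]-4,4-dimethyl-2-(4,4,5,5-tetramethyl-1,3,2-dioxaborolan-2-yl)hexyl]-6-(triethylsilyl)hepta-2,6-dienoate | C=C(CC/C=C(/C(=O)OCC[Si](C)(C)C)C[C@@H](B1OC(C)(C)C(C)(C)O1)CC(C)(C)CCO[Si](C)(C)C(C)(C)C)[Si](CC)(CC)CC | intermediate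
16 | 2-(trimethylsilyl)ethyl (2E)-2-[(2S)-6-[(tert-butyldimethylsilyl)oxy]-2-hydroxy-4,4-dimethylhexyl]-6-(triethylsilyl)hepta-2,6-dienoate | C=C(CC/C=C(/C(=O)OCC[Si](C)(C)C)C[C@@H](O)CC(C)(C)CCO[Si](C)(C)C(C)(C)C)[Si](CC)(CC)CC | intermediate
17 | 2-(trimethylsilyl)ethyl (2E)-2-[(2S)-6-[(tert-butyldimethylsilyl)oxy]-4,4-dimethyl-2-{[(2Z)-2-methylbut-2-enoyl]oxy}hexyl]-6-(triethylsilyl)hepta-2,6-dienoate | C=C(CC/C=C(/C(=O)OCC[Si](C)(C)C)C[C@@H](OC(=O)/C(C)=C\C)CC(C)(C)CCO[Si](C)(C)C(C)(C)C)[Si](CC)(CC)CC | intermediate
18 | 2-(trimethylsilyl)ethyl (2E)-2-[(2S)-6-[(tert-butyldimethylsilyl)oxy]-4,4-dimethyl-2-{[(2Z)-2-methylbut-2-enoyl]oxy}hexyl]-6-iodohepta-2,6-dienoate | C=C(I)CC/C=C(/C(=O)OCC[Si](C)(C)C)C[C@@H](OC(=O)/C(C)=C\C)CC(C)(C)CCO[Si](C)(C)C(C)(C)C | intermediate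
19 | 2-(trimethylsilyl)ethyl (2E)-2-[(2S)-6-hydroxy-4,4-dimethyl-2-{[(2Z)-2-methylbut-2-enoyl]oxy}hexyl]-6-iodohepta-2,6-dienoate | C=C(I)CC/C=C(/C(=O)OCC[Si](C)(C)C)C[C@@H](OC(=O)/C(C)=C\C)CC(C)(C)CCO | intermediate
20 | 2-(trimethylsilyl)ethyl (2E)-2-[(2S)-4,4-dimethyl-2-{[(2Z)-2-methylbut-2-enoyl]oxy}-6-oxohexyl]-6-iodohepta-2,6-dienoate | C=C(I)CC/C=C(/C(=O)OCC[Si](C)(C)C)C[C@@H](OC(=O)/C(C)=C\C)CC(C)(C)CC=O | intermediate
21 | 2-(trimethylsilyl)ethyl (1E,6S,10S)-6-hydroxy-8,8-dimethyl-5-methylidene-10-{[(2Z)-2-methylbut-2-enoyl]oxy}cycloundec-1-ene-1-carboxylate | C=C1CC/C=C(/C(=O)OCC[Si](C)(C)C)C[C@@H](OC(=O)/C(C)=C\C)CC(C)(C)C[C@@H]1O | intermediate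
22 | (1E,6S,10S)-6-hydroxy-8,8-dimethyl-5-methylidene-10-{[(2Z)-2-methylbut-2-enoyl]oxy}cycloundec-1-ene-1-carboxylic acid (CNP0263820.1) | C=C1CC/C=C(/C(=O)O)C[C@@H](OC(=O)/C(C)=C\C)CC(C)(C)C[C@@H]1O | target

## Step count and least certain steps

Total step count: 15. Longest linear sequence: 11 steps (steps 1 to 3, then 8 to 15; the branch through steps 4, 5 and 7 is equally long).

**Step 8 (key step).** The most likely failure is inhibition of the cationic palladium intermediate by the iodide left from the lithium–iodine exchange and by the bromide released from 11. The metallate shift then stalls and direct Suzuki-type transfer from boron takes over. A secondary risk is insertion of the pendant C1=C15 alkene into the alkenylpalladium, since palladium on C5 is cis to the C3 tether.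

The fallback replaces the three-component shift by a two-stage sequence of known reactions. It sets out from ate complex 14 and bromo enoate 11 and returns at 15.
- Treating 14 with I2 and then NaOMe (Zweifel olefination) should give the terminal alkene tert-butyl[(3,3-dimethylhex-5-en-1-yl)oxy]dimethylsilane F1.
- Enantioselective diboration (B2pin2, Pt(dba)3, TADDOL-derived phosphonite) should convert it to the vicinal bis(boronate) tert-butyl{[(5R)-3,3-dimethyl-5,6-bis(4,4,5,5-tetramethyl-1,3,2-dioxaborolan-2-yl)hexyl]oxy}dimethylsilane F2.
- The primary boronate of F2 would be cross-coupled selectively with 11 (Pd(OAc)2, RuPhos, KOH, THF/H2O) to give 15. Halide ions do not interfere in this mode.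

**Step 14.** The most likely failure is poor facial selectivity at the C11 aldehyde. The ring conformation in the closing transition state may oppose the ligand, and C7 is too distant to help. Competing intermolecular coupling is countered by dilution.

The fallback sets out from 21, obtained as a mixture of C11 epimers, and returns to 21. Dess–Martin oxidation of the mixture would give the cross-conjugated enone 2-(trimethylsilyl)ethyl (1E,10S)-8,8-dimethyl-5-methylidene-10-{[(2Z)-2-methylbut-2-enoyl]oxy}-6-oxocycloundec-1-ene-1-carboxylate F4. Corey–Bakshi–Shibata reduction (2-methyl-CBS-oxazaborolidine, catecholborane, toluene, −78 °C) would then set C11 under reagent control.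

**Step 10.** Two processes threaten: isomerisation of the angeloyl unit to the tigloyl unit during the heated acylation, and cyclisation of the gamma-hydroxy ester 16 onto C14 while acylation is slow.

The fallback builds the angelate on the substrate at low temperature. It sets out from 16 and returns at 17.
- Esterification of 16 with 2-[bis(2,2,2-trifluoroethoxy)phosphoryl]propanoic acid (DCC, DMAP, CH2Cl2, 0 °C → rt) would give 2-(trimethylsilyl)ethyl (2E)-2-[(2S)-2-({2-[bis(2,2,2-trifluoroethoxy)phosphoryl]propanoyl}oxy)-6-[(tert-butyldimethylsilyl)oxy]-4,4-dimethylhexyl]-6-(triethylsilyl)hepta-2,6-dienoate F3.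
- Still–Gennari olefination with acetaldehyde (KN(SiMe3)2, 18-crown-6, THF, −78 °C) would form the (Z)-2-methylbut-2-enoate directly, giving 17.

## Further compounds

F1 | step 8 | tert-butyl[(3,3-dimethylhex-5-en-1-yl)oxy]dimethylsilane | C=CCC(C)(C)CCO[Si](C)(C)C(C)(C)C
F2 | step 8 | tert-butyl{[(5R)-3,3-dimethyl-5,6-bis(4,4,5,5-tetramethyl-1,3,2-dioxaborolan-2-yl)hexyl]oxy}dimethylsilane | CC1(C)OB(C[C@@H](B2OC(C)(C)C(C)(C)O2)CC(C)(C)CCO[Si](C)(C)C(C)(C)C)OC1(C)C
F3 | step 10 | 2-(trimethylsilyl)ethyl (2E)-2-[(2S)-2-({2-[bis(2,2,2-trifluoroethoxy)phosphoryl]propanoyl}oxy)-6-[(tert-butyldimethylsilyl)oxy]-4,4-dimethylhexyl]-6-(triethylsilyl)hepta-2,6-dienoate (mixture at the phosphonate carbon) | C=C(CC/C=C(/C(=O)OCC[Si](C)(C)C)C[C@@H](OC(=O)C(C)P(=O)(OCC(F)(F)F)OCC(F)(F)F)CC(C)(C)CCO[Si](C)(C)C(C)(C)C)[Si](CC)(CC)CC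
F4 | step 14 | 2-(trimethylsilyl)ethyl (1E,10S)-8,8-dimethyl-5-methylidene-10-{[(2Z)-2-methylbut-2-enoyl]oxy}-6-oxocycloundec-1-ene-1-carboxylate | C=C1CC/C=C(/C(=O)OCC[Si](C)(C)C)C[C@@H](OC(=O)/C(C)=C\C)CC(C)(C)CC1=O
A1 | alternative 1 | 4-[(tert-butyldimethylsilyl)oxy]-1,2-diethenyl-2-{[(4-methoxyphenyl)methoxy]methyl}-6,6-dimethylcycloheptan-1-ol, vinyl groups cis (one diastereomer with respect to the silyloxy carbon drawn; that relation is lost in the rearrangement) | C=C[C@@]1(O)CC(C)(C)C[C@H](O[Si](C)(C)C(C)(C)C)C[C@]1(C=C)COCc1ccc(OC)cc1
A2 | alternative 1 | eleven-membered C11 ketone with ring-cis C4=C5 olefin, C14 as 4-methoxybenzyl ether and C7 as tert-butyldimethylsilyl ether | O=C1CCC/C=C(/COCc2ccc(OC)cc2)C[C@@H](O[Si](C)(C)C(C)(C)C)CC(C)(C)C1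
A3 | alternative 2 | acyclic C10 diethyl phosphate with C11=C1 (E) olefin, ring-cis-configured enoate silylethyl ester, and a C7 carbon bearing trimethylsilyl and triethylsilyloxy next to the C8=C9 prenyl-type olefin (racemic at C7) | CCOP(=O)(OCC)OC/C=C(\C)CC/C=C(/C(=O)OCC[Si](C)(C)C)CC(O[Si](CC)(CC)CC)([Si](C)(C)C)C=C(C)C
A4 | alternative 2 | eleven-membered C7 ketone with C9 gem-dimethyl, C11=C1 trisubstituted olefin and ring-cis enoate silylethyl ester | C/C1=C\CC(C)(C)CC(=O)C/C(C(=O)OCC[Si](C)(C)C)=C\CC1
A5 | alternative 3 | twelve-membered cyclic sulfone bridging C4 and C5, with tert-butyl ester on C5, triethylsilyl ether at C7, tert-butyldimethylsilyl ether at C11 and methylene on C1 (C5 unassigned) | C=C1CCCS(=O)(=O)C(C(=O)OC(C)(C)C)C[C@@H](O[Si](CC)(CC)CC)CC(C)(C)C[C@@H]1O[Si](C)(C)C(C)(C)C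
A6 | alternative 3 | eleven-membered ring-cis enoate tert-butyl ester with C7 triethylsilyl ether and C11 tert-butyldimethylsilyl ether | C=C1CC/C=C(/C(=O)OC(C)(C)C)C[C@@H](O[Si](CC)(CC)CC)CC(C)(C)C[C@@H]1O[Si](C)(C)C(C)(C)C
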